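**Plan**

1. Atom labels C1–C30 follow the target SMILES (ring A = C7–C8–C9–C10–C11, ring C = C9–C10–C11–C13–C14–C15, ring B = C13–C14–C15–C16–C26). Retrosynthesis: free both methyl ketones, put ketones back on the one-carbon bridges C10 and C14, cut ring B at C13–C26, then the arm bonds C16–C26 and C15=C16, cut ring A at C8–C9 (aldol) and the arm at C7–C11 (Michael).
2. Enabling feature: C10, the one-carbon bridge between bridgeheads C9 and C11, lies β,γ to the C7=C8 alkene. As a ketone it lets C9 add to a C8 aldehyde on the arm at quaternary C11, and because C9 is a bridgehead the alkene can afterwards only sit at C7=C8.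
3. Forward, first half: one cis-cyclopropane aldehyde (from caronic anhydride) serves twice. Its nitroalkene is joined to ring C (from 4,4-dimethoxycyclohexanone) at C11; a Nef reaction and the aldol close ring A; the C8 oxygen leaves through an enol triflate.
4. Forward, second half: the C14 ketone is unmasked, the second aldehyde is attached at C15, a vinyl group is added at C16, and palladium-mediated attack of the C13 enol ether on that vinyl group closes ring B. Alkene migration, removal of both bridge ketones and ketal hydrolysis finish.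
5. Stereochemistry: both cyclopropanes come from one alkaloid-mediated opening of the meso anhydride; C11 from an (R)-1-phenylethylamine imine; C9 from C11 (cis bridge); C15 and C13 from an arm placed on the endo face and closed without epimerisation, which puts both alkene bridges on the same face of ring C.

Key step: step 12

Assumption: quinidine opens caronic anhydride in the sense it shows with other cis-fused bicyclic succinic anhydrides, giving hemiester 2; if the opposite sense were found, quinine would be used and nothing else changes.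
Conventions: Kcp = the cis-2,2-dimethyl-3-[2-(2-methyl-1,3-dioxolan-2-yl)ethyl]cyclopropyl group of aldehyde 9, attached through the carbon that carries the formyl group in 9. Exo = the face of ring C turned toward the C10 bridge; endo = the face turned toward the C7=C8 bridge.

**Route**

Step 1
Reactants: 1 caronic anhydride
Product: 2 (1S,3R)-3-(methoxycarbonyl)-2,2-dimethylcyclopropane-1-carboxylic acid
Conditions: MeOH (3 equiv), quinidine (1.1 equiv), toluene, −55 °C
Reagents that add atoms: methanol, CO
Why: Alkaloid-mediated desymmetrising methanolysis of a meso anhydride: quinidine acts as a chiral general base and delivers methanol to one of the two enantiotopic carbonyl groups, which fixes both cyclopropane stereocentres of each half of the target at once.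

Step 2
Reactants: 2 hemiester
Product: 4 methyl (1R,3S)-3-formyl-2,2-dimethylcyclopropane-1-carboxylate, via acid chloride 3 (not isolated)
Conditions: (COCl)2, DMF (cat.), CH2Cl2, 0 to 23 °C; then LiAlH(OtBu)3, THF, −78 °C
Reagents that add atoms: none
Why: Acyl chloride half-reduction: the hindered hydride LiAlH(OtBu)3 stops at the aldehyde at −78 °C and does not touch the methyl ester, and the cis relationship is kept because no base is present.

Step 3
Reactants: 4 aldehyde ester; 5 1-(triphenylphosphoranylidene)propan-2-one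
Product: 6 methyl (1R,3S)-2,2-dimethyl-3-[(E)-3-oxobut-1-enyl]cyclopropane-1-carboxylate
Conditions: toluene, 80 °C
Reagents that add atoms: none
Why: Wittig olefination with a stabilised acyl ylide is neutral enough to leave the epimerisable cis aldehyde intact and gives the (E)-enone.

Step 4
Reactants: 6 enone ester
Product: 7 methyl (1R,3S)-2,2-dimethyl-3-(3-oxobutyl)cyclopropane-1-carboxylate
Conditions: H2 (1 atm), RhCl(PPh3)3 (5 mol%), benzene, 23 °C
Reagents that add atoms: none
Why: Homogeneous hydrogenation with RhCl(PPh3)3 saturates the disubstituted enone C=C and, unlike heterogeneous palladium, should not open the adjacent cyclopropane.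

Step 5
Reactants: 7 keto ester
Product: 8 methyl (1R,3S)-2,2-dimethyl-3-[2-(2-methyl-1,3-dioxolan-2-yl)ethyl]cyclopropane-1-carboxylate
Conditions: ethylene glycol, p-TsOH (cat.), benzene, reflux, Dean–Stark trap
Reagents that add atoms: ethylene glycol, OCCO
Why: Acid-catalysed ketalisation with azeotropic removal of water masks the methyl ketone as a dioxolane that withstands the hydrides, enolates, organometallics and hydrazine used later.

Step 6
Reactants: 8 ketal ester
Product: 9 (1R,3S)-2,2-dimethyl-3-[2-(2-methyl-1,3-dioxolan-2-yl)ethyl]cyclopropane-1-carbaldehyde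
Conditions: iBu2AlH (1.05 equiv), CH2Cl2, −78 °C; aq. potassium sodium tartrate
Reagents that add atoms: none
Why: Ester half-reduction with iBu2AlH at −78 °C, where the tetrahedral aluminium hemiacetal persists until work-up, gives the cis aldehyde that serves both halves of the target.

Step 7
Reactants: 9 aldehyde; 10 nitromethane
Product: 13 2-[2-[(1S,3S)-2,2-dimethyl-3-[(E)-2-nitroethenyl]cyclopropyl]ethyl]-2-methyl-1,3-dioxolane, via nitro alcohol 11 (not isolated), via mesylate 12 (not isolated)
Conditions: MeNO2 (5 equiv), KOtBu (10 mol%), THF/t-BuOH, 0 °C; then MsCl, Et3N, CH2Cl2, −20 to 0 °C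
Reagents that add atoms: none
Why: Henry reaction followed by mesylation and E1cB elimination gives the (E)-nitroalkene; the elimination should be fast enough that the cyclopropylcarbinyl mesylate has no time to ionise.

Step 8
Reactants: 14 4,4-dimethoxycyclohexanone; 15 iodomethane
Product: 16 4,4-dimethoxy-2-methylcyclohexan-1-one (racemic)
Conditions: LDA, THF, −78 °C; MeI, −78 to 0 °C
Reagents that add atoms: none
Why: Kinetic enolate alkylation of a symmetrical ketone gives the racemic 2-methyl ketone, whose stereocentre is erased again in step 10.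

Step 9
Reactants: 16 2-methyl ketone
Product: 17 N-[(1R)-1-phenylethyl] ketimine of 16
Conditions: (R)-1-phenylethylamine (1.05 equiv), 4 Å molecular sieves, toluene, 60 °C
Reagents that add atoms: (R)-1-phenylethylamine, C[C@@H](N)c1ccccc1
Why: Acid-free condensation of the ketone with the primary amine over molecular sieves gives the ketimine and leaves the dimethyl ketal intact.

Step 10
Reactants: 17 ketimine; 13 nitroalkene
Product: 19 (2S)-4,4-dimethoxy-2-methyl-2-[1-(Kcp)-2-nitroethyl]cyclohexan-1-one (C7 epimers), via adduct imine 18 (not isolated)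
Conditions: THF, 23 to 45 °C; then AcOH/NaOAc buffer (pH 5), H2O, THF, 23 °C
Reagents that add atoms: water, O
Why: Deracemising Michael addition of a chiral ketimine: the more substituted secondary enamine tautomer adds to the nitroalkene through a compact aza-ene-type transition state on the face turned away from the phenyl group, which creates quaternary C11 in the sense known for 2-methylcyclohexanone imines (the (R)-amine leading to the configuration drawn), while the C7 centre is of no consequence; buffered hydrolysis then frees the ketone.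

Step 11
Reactants: 19 γ-nitro ketone
Product: 21 (2S)-4,4-dimethoxy-2-methyl-2-[1-(Kcp)-2-oxoethyl]cyclohexan-1-one (C7 epimers), via sodium nitronate 20 (not isolated)
Conditions: NaOMe (1.05 equiv), MeOH, 0 °C; O3, CH2Cl2/MeOH, −78 °C; then AcOH, −78 °C
Reagents that add atoms: ozone, [O-][O+]=O
Why: Nef reaction in its ozonolytic variant: the C=N bond of the nitronate is cleaved at −78 °C to the aldehyde under conditions that spare both ketals, and the molecule has no C=C bond at this stage.

Step 12
Reactants: 21 γ-keto aldehyde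
Product: 22 (1S,5R)-6-hydroxy-3,3-dimethoxy-1-methyl-7-(Kcp)bicyclo[3.2.1]octan-8-one (epimers at C7 and C8)
Conditions: K2CO3 (0.3 equiv), MeOH, 0 to 23 °C
Reagents that add atoms: none
Why: K2CO3 in methanol reversibly enolises the C10 ketone, and since C11 is quaternary only C9 can be deprotonated; the enolate carbon adds to the C8 aldehyde of the arm on C11 and the alkoxide is protonated by the solvent. This is a base-mediated intramolecular aldol addition of a 1,4-dicarbonyl compound, the reaction by which γ-keto aldehydes and 1,4-diketones close to five-membered rings. Ring A (C7–C8–C9–C10–C11) closes in a 5-(enolendo)-exo-trig mode and C10 becomes the one-carbon bridge of a bicyclo[3.2.1]octane. C9 is controlled by C11, because the new bond can only form on the ring face that carries the arm (a cis bridge), whereas the C8 carbinol and the epimerisable C7 are left uncontrolled since both become sp2 in steps 13 to 15. The step needs addition without condensation and a single nucleophilic site: dehydration toward C9 is forbidden by Bredt's rule and C7–H is not acidic in the aldol, the C14 and side-chain ketones are masked as ketals, and the aldehyde enolate at C7 has no carbonyl group within reach.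

Step 13
Reactants: 22 aldol
Product: 23 (1S,5R)-3,3-dimethoxy-1-methyl-7-(Kcp)bicyclo[3.2.1]octane-6,8-dione (C7 epimers)
Conditions: Pr4N[RuO4] (5 mol%), N-methylmorpholine N-oxide, 4 Å molecular sieves, CH2Cl2, 23 °C
Reagents that add atoms: none
Why: Ley–Griffith oxidation under neutral conditions converts the carbinol into the C8 ketone without retro-aldol cleavage; the 1,3-diketone cannot enolise between the carbonyl groups because C9 is a bridgehead.

Step 14
Reactants: 23 diketone
Product: 24 (1S,5R)-3,3-dimethoxy-1-methyl-8-oxo-7-(Kcp)bicyclo[3.2.1]oct-6-en-6-yl trifluoromethanesulfonate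
Conditions: KHMDS, THF, −78 °C; PhNTf2, −78 to 0 °C
Reagents that add atoms: N-phenylbis(trifluoromethanesulfonimide), O=S(=O)(N(c1ccccc1)S(=O)(=O)C(F)(F)F)C(F)(F)F
Why: Enol triflate formation: the only enolisable position is C7 (C9 bridgehead, C11 quaternary), so KHMDS gives one enolate, which PhNTf2 sulfonylates on oxygen and thereby fixes the double bond at C7=C8 whatever the C7 and C8 configurations were.

Step 15
Reactants: 24 enol triflate
Product: 25 (1S,5R)-3,3-dimethoxy-1-methyl-7-(Kcp)bicyclo[3.2.1]oct-6-en-8-one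
Conditions: Pd(OAc)2 (5 mol%), PPh3 (10 mol%), Et3N, HCO2H, DMF, 60 °C
Reagents that add atoms: none
Why: Palladium-catalysed formate reduction of an enol triflate (oxidative addition to zerovalent palladium, formate exchange, loss of CO2, reductive elimination) replaces the triflate by hydrogen and keeps the alkene position.

Step 16
Reactants: 25 ketal enone
Product: 26 (1S,5R)-1-methyl-7-(Kcp)bicyclo[3.2.1]oct-6-ene-3,8-dione
Conditions: pyridinium p-toluenesulfonate (cat.), acetone/H2O 20:1, 23 °C
Reagents that add atoms: water, O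
Why: Acetal hydrolysis under mild acid: the acyclic dimethyl ketal is cleaved much faster than the dioxolane, which unmasks C14 selectively.

Step 17
Reactants: 26 diketone; 9 aldehyde
Product: 27 (1S,5S)-4-[hydroxy(Kcp)methyl]-1-methyl-7-(Kcp)bicyclo[3.2.1]oct-6-ene-3,8-dione (arm on C15; epimers at C15 and the carbinol)
Conditions: LDA (1.05 equiv), THF, −78 °C; then 9, −78 °C; aq. NH4Cl
Reagents that add atoms: none
Why: Directed aldol addition: LDA removes a proton from the less hindered C15 methylene (C13 is neopentylic, next to quaternary C11, and the C10 ketone has no enolisable position) and the lithium enolate adds to the aldehyde at −78 °C.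

Step 18
Reactants: 27 aldol adduct
Product: 29 (1S,5S,4E)-1-methyl-7-(Kcp)-4-[(Kcp)methylidene]bicyclo[3.2.1]oct-6-ene-3,8-dione, via acetate 28 (not isolated)
Conditions: Ac2O, DMAP, Et3N, CH2Cl2, 23 °C; then DBU, 23 °C
Reagents that add atoms: none
Why: Acetylation followed by E1cB elimination with DBU gives the thermodynamically preferred (E)-alkylidene ketone without generating a cyclopropylcarbinyl cation.

Step 19
Reactants: 29 enone; 30 vinylmagnesium bromide
Product: 32 (1S,5S)-1-methyl-7-(Kcp)-4-[1-(Kcp)prop-2-enyl]bicyclo[3.2.1]oct-6-ene-3,8-dione (arm endo at C15; C16 as drawn), via silyl enol ether 31 (not isolated)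
Conditions: CH2=CHMgBr (1.5 equiv), CuBr·SMe2 (20 mol%), Me3SiCl (2 equiv), THF, −78 °C; then K2CO3, MeOH, 0 °C
Reagents that add atoms: none
Why: Copper-catalysed conjugate addition of the vinyl Grignard reagent, accelerated by Me3SiCl so that it outruns 1,2-addition to the ketones, should occur on the exo face of the s-cis enone and set C16; methanolysis of the silyl enol ether protonates C15 from the exo face and, being reversible, leaves the arm in the more stable endo (equatorial) position.

Step 20
Reactants: 32 vinyl ketone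
Product: 33 C13=C14 tert-butyldimethylsilyl enol ether of 32
Conditions: LDA, THF, −78 °C; then tBuMe2SiOTf, −78 °C
Reagents that add atoms: tert-butyldimethylsilyl trifluoromethanesulfonate, CC(C)(C)[Si](C)(C)OS(=O)(=O)C(F)(F)F
Why: Kinetic enolisation: LDA removes a proton from the C13 methylene rather than from the tertiary, branched C15, so the C15 configuration survives and the enolate is trapped as a regiodefined silyl enol ether.

Step 21
Reactants: 33 silyl enol ether
Product: 34 syn-tricyclo[4.2.1.1(2,5)]decene-dione (target numbering: ketones at C10 and C14, C7=C8, exocyclic C26=C27H2, H on C16 pointing inward, both side chains as dioxolanes)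
Conditions: Pd(OAc)2 (1.1 equiv), MeCN, 23 to 40 °C
Reagents that add atoms: none
Why: Palladium-mediated cycloalkenylation of a silyl enol ether (an intramolecular relative of the Saegusa–Ito oxidation, divalent palladium): the palladium enolate at C13 cannot lose a β-hydride because C11 is quaternary, so it inserts the vinyl group held on the endo face in a 5-exo closure (C13–C26) and β-hydride elimination leaves the exocyclic C26=C27 alkene; as the step is neutral and irreversible and C15 is not epimerised, the new bridge must form on the face that already carries the C7=C8 bridge, which sets C13.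

Step 22
Reactants: 34 exocyclic alkene
Product: 35 tricyclic diene-dione (C16=C26 in the ring, methyl C27 on C26; ketones at C10 and C14)
Conditions: CoCl(C36H52N2O2) [chloro cobalt complex of N,N′-bis(3,5-di-tert-butylsalicylidene)cyclohexane-1,2-diamine, trivalent cobalt] (5 mol%), PhSiH3 (5 mol%), benzene, 23 °C
Reagents that add atoms: none
Why: Hydrogen-atom-transfer alkene isomerisation: the cobalt hydride adds H to the unhindered exocyclic CH2, and the tertiary C26 radical gives back a hydrogen atom from C16 (C13 is a bridgehead), which moves the double bond to the tetrasubstituted, cyclopropane-conjugated ring position and removes the inward-pointing C16 hydrogen.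

Step 23
Reactants: 35 diene-dione
Product: 37 bis(ethylene ketal) of the target, via bis-hydrazone 36 (not isolated)
Conditions: N2H4·H2O, AcOH (cat.), EtOH, 80 °C, under argon; then KOtBu, DMSO, 23 °C
Reagents that add atoms: none
Why: Wolff–Kishner reduction of both non-enolisable bridge ketones through their hydrazones, run in the room-temperature KOtBu/DMSO variant because cis-alkyl vinylcyclopropanes undergo homo-1,5-hydrogen shifts on strong heating; dioxolanes and alkenes are inert to the base.

Step 24
Reactants: 37 bis-ketal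
Product: 38 target CNP0300925.1
Conditions: pyridinium p-toluenesulfonate, acetone/H2O 10:1, 40 °C
Reagents that add atoms: water, O
Why: Mild acid-catalysed ketal hydrolysis frees both methyl ketones; the weak acid avoids protonating the vinylcyclopropane alkenes.

**Compound list**

1 | caronic anhydride (cis-6,6-dimethyl-3-oxabicyclo[3.1.0]hexane-2,4-dione, meso) | CC1(C)[C@H]2[C@@H]1C(=O)OC2=O | starting material
2 | (1S,3R)-3-(methoxycarbonyl)-2,2-dimethylcyclopropane-1-carboxylic acid | OC(=O)[C@H]1[C@@H](C(=O)OC)C1(C)C | intermediate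
3 | methyl (1R,3S)-3-(chlorocarbonyl)-2,2-dimethylcyclopropane-1-carboxylate | ClC(=O)[C@H]1[C@@H](C(=O)OC)C1(C)C | intermediate (not isolated)
4 | methyl (1R,3S)-3-formyl-2,2-dimethylcyclopropane-1-carboxylate | O=C[C@H]1[C@@H](C(=O)OC)C1(C)C | intermediate
5 | 1-(triphenylphosphoranylidene)propan-2-one | CC(=O)C=P(c1ccccc1)(c1ccccc1)c1ccccc1 | starting material
6 | methyl (1R,3S)-2,2-dimethyl-3-[(E)-3-oxobut-1-enyl]cyclopropane-1-carboxylate | CC(=O)/C=C/[C@H]1[C@@H](C(=O)OC)C1(C)C | intermediate
7 | methyl (1R,3S)-2,2-dimethyl-3-(3-oxobutyl)cyclopropane-1-carboxylate | CC(=O)CC[C@H]1[C@@H](C(=O)OC)C1(C)C | intermediate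
8 | methyl (1R,3S)-2,2-dimethyl-3-[2-(2-methyl-1,3-dioxolan-2-yl)ethyl]cyclopropane-1-carboxylate | CC2(OCCO2)CC[C@H]1[C@@H](C(=O)OC)C1(C)C | intermediate
9 | (1R,3S)-2,2-dimethyl-3-[2-(2-methyl-1,3-dioxolan-2-yl)ethyl]cyclopropane-1-carbaldehyde | CC2(OCCO2)CC[C@H]1[C@@H](C=O)C1(C)C | intermediate
10 | nitromethane | C[N+](=O)[O-] | starting material
11 | 1-(Kcp)-2-nitroethanol (carbinol epimers) | CC2(OCCO2)CC[C@H]1[C@@H](C(O)C[N+](=O)[O-])C1(C)C | intermediate (not isolated)
12 | methanesulfonate of 11 | CC2(OCCO2)CC[C@H]1[C@@H](C(OS(C)(=O)=O)C[N+](=O)[O-])C1(C)C | intermediate (not isolated)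
13 | 2-[2-[(1S,3S)-2,2-dimethyl-3-[(E)-2-nitroethenyl]cyclopropyl]ethyl]-2-methyl-1,3-dioxolane (cis, ring as in 9) | CC2(OCCO2)CC[C@H]1[C@@H](/C=C/[N+](=O)[O-])C1(C)C | intermediate
14 | 4,4-dimethoxycyclohexanone | COC1(OC)CCC(=O)CC1 | starting material
15 | iodomethane | CI | starting material
16 | 4,4-dimethoxy-2-methylcyclohexan-1-one (racemic) | COC1(OC)CCC(=O)C(C)C1 | intermediate
17 | N-[(1R)-1-phenylethyl] ketimine of 16 | COC1(OC)CCC(=N[C@H](C)c2ccccc2)C(C)C1 | intermediate
18 | N-[(1R)-1-phenylethyl] ketimine of 19 | CC2(OCCO2)CC[C@H]1[C@@H](C(C[N+](=O)[O-])[C@@]3(C)C(=N[C@H](C)c4ccccc4)CCC(OC)(OC)C3)C1(C)C | intermediate (not isolated)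
19 | (2S)-4,4-dimethoxy-2-methyl-2-[1-(Kcp)-2-nitroethyl]cyclohexan-1-one (C7 epimers) | CC2(OCCO2)CC[C@H]1[C@@H](C(C[N+](=O)[O-])[C@@]3(C)C(=O)CCC(OC)(OC)C3)C1(C)C | intermediate
20 | sodium nitronate of 19 | CC2(OCCO2)CC[C@H]1[C@@H](C(C=[N+]([O-])[O-])[C@@]3(C)C(=O)CCC(OC)(OC)C3)C1(C)C.[Na+] | intermediate (not isolated)
21 | (2S)-4,4-dimethoxy-2-methyl-2-[1-(Kcp)-2-oxoethyl]cyclohexan-1-one (C7 epimers) | CC2(OCCO2)CC[C@H]1[C@@H](C(C=O)[C@@]3(C)C(=O)CCC(OC)(OC)C3)C1(C)C | intermediate
22 | (1S,5R)-6-hydroxy-3,3-dimethoxy-1-methyl-7-(Kcp)bicyclo[3.2.1]octan-8-one (epimers at C7 and C8) | CC2(OCCO2)CC[C@H]1[C@@H](C3C(O)[C@@H]4C(=O)[C@@]3(C)CC(OC)(OC)C4)C1(C)C | intermediate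
23 | (1S,5R)-3,3-dimethoxy-1-methyl-7-(Kcp)bicyclo[3.2.1]octane-6,8-dione (C7 epimers) | CC2(OCCO2)CC[C@H]1[C@@H](C3C(=O)[C@@H]4C(=O)[C@@]3(C)CC(OC)(OC)C4)C1(C)C | intermediate
24 | (1S,5R)-3,3-dimethoxy-1-methyl-8-oxo-7-(Kcp)bicyclo[3.2.1]oct-6-en-6-yl trifluoromethanesulfonate | CC2(OCCO2)CC[C@H]1[C@@H](C3=C(OS(=O)(=O)C(F)(F)F)[C@@H]4C(=O)[C@@]3(C)CC(OC)(OC)C4)C1(C)C | intermediate
25 | (1S,5R)-3,3-dimethoxy-1-methyl-7-(Kcp)bicyclo[3.2.1]oct-6-en-8-one | CC2(OCCO2)CC[C@H]1[C@@H](C3=C[C@@H]4C(=O)[C@@]3(C)CC(OC)(OC)C4)C1(C)C | intermediate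
26 | (1S,5R)-1-methyl-7-(Kcp)bicyclo[3.2.1]oct-6-ene-3,8-dione | CC2(OCCO2)CC[C@H]1[C@@H](C3=C[C@@H]4C(=O)[C@@]3(C)CC(=O)C4)C1(C)C | intermediate
27 | (1S,5S)-4-[hydroxy(Kcp)methyl]-1-methyl-7-(Kcp)bicyclo[3.2.1]oct-6-ene-3,8-dione (epimers at C15 and the carbinol) | CC2(OCCO2)CC[C@H]1[C@@H](C3=C[C@@H]4C(=O)[C@@]3(C)CC(=O)C4C(O)[C@@H]5[C@H](CCC6(C)OCCO6)C5(C)C)C1(C)C | intermediate
28 | acetate of 27 | CC2(OCCO2)CC[C@H]1[C@@H](C3=C[C@@H]4C(=O)[C@@]3(C)CC(=O)C4C(OC(C)=O)[C@@H]5[C@H](CCC6(C)OCCO6)C5(C)C)C1(C)C | intermediate (not isolated)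
29 | (1S,5S,4E)-1-methyl-7-(Kcp)-4-[(Kcp)methylidene]bicyclo[3.2.1]oct-6-ene-3,8-dione | CC2(OCCO2)CC[C@H]1[C@@H](C3=C[C@@H]4C(=O)[C@@]3(C)CC(=O)/C4=C/[C@@H]5[C@H](CCC6(C)OCCO6)C5(C)C)C1(C)C | intermediate
30 | vinylmagnesium bromide | C=C[Mg]Br | starting material
31 | C14=C15 trimethylsilyl enol ether of 32 | CC2(OCCO2)CC[C@H]1[C@@H](C3=C[C@@H]4C(=O)[C@@]3(C)CC(O[Si](C)(C)C)=C4[C@@H](C=C)[C@@H]5[C@H](CCC6(C)OCCO6)C5(C)C)C1(C)C | intermediate (not isolated)
32 | (1S,5S)-1-methyl-7-(Kcp)-4-[1-(Kcp)prop-2-enyl]bicyclo[3.2.1]oct-6-ene-3,8-dione (arm endo at C15) | CC2(OCCO2)CC[C@H]1[C@@H](C3=C[C@@H]4C(=O)[C@@]3(C)CC(=O)[C@@H]4[C@@H](C=C)[C@@H]5[C@H](CCC6(C)OCCO6)C5(C)C)C1(C)C | intermediate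
33 | C13=C14 tert-butyldimethylsilyl enol ether of 32 | CC2(OCCO2)CC[C@H]1[C@@H](C3=C[C@@H]4C(=O)[C@@]3(C)C=C(O[Si](C)(C)C(C)(C)C)[C@@H]4[C@@H](C=C)[C@@H]5[C@H](CCC6(C)OCCO6)C5(C)C)C1(C)C | intermediate
34 | syn-tricyclic 10,14-dione with C7=C8 and exocyclic C26=C27H2, bis-dioxolane | CC7(OCCO7)CC[C@H]1[C@@H](C2=C[C@@H]3C(=O)[C@@]2(C)[C@H]2C(=O)[C@@H]3[C@H]([C@@H]4[C@H](CCC5(C)OCCO5)C4(C)C)C2=C)C1(C)C | intermediate
35 | syn-tricyclic 10,14-dione with C7=C8 and C16=C26, bis-dioxolane | CC7(OCCO7)CC[C@H]1[C@@H](C2=C[C@@H]3C(=O)[C@@]2(C)[C@H]2C(=O)[C@@H]3C([C@@H]4[C@H](CCC5(C)OCCO5)C4(C)C)=C2C)C1(C)C | intermediate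
36 | bis-hydrazone of 35 | CC7(OCCO7)CC[C@H]1[C@@H](C2=C[C@@H]3C(=NN)[C@@]2(C)[C@H]2C(=NN)[C@@H]3C([C@@H]4[C@H](CCC5(C)OCCO5)C4(C)C)=C2C)C1(C)C | intermediate (not isolated)
37 | bis(ethylene ketal) of the target | CC7(OCCO7)CC[C@H]1[C@@H](C2=C[C@@H]3C[C@@]2(C)[C@H]2C[C@@H]3C([C@@H]4[C@H](CCC5(C)OCCO5)C4(C)C)=C2C)C1(C)C | intermediate
38 | CNP0300925.1: syn-4,6-dimethyltricyclo[4.2.1.1(2,5)]deca-3,7-diene carrying at C3 and C7 a cis-2,2-dimethyl-3-(3-oxobutyl)cyclopropyl group | CC(=O)CC[C@H]1[C@@H](C2=C[C@@H]3C[C@@]2(C)[C@H]2C[C@@H]3C([C@@H]3[C@H](CCC(C)=O)C3(C)C)=C2C)C1(C)C | target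

**Count and weak points**

Total steps: 24. Longest linear sequence: 22 steps (steps 1–7 and 10–24, from caronic anhydride); steps 8 and 9 form a two-step side branch.

Steps most likely to fail:

1. Step 21. Closing ring B on the endo face forces ring C into a boat and stacks the new bridge against the C7=C8 bridge. Carbon–carbon bond formation may therefore be outrun by protodesilylation of the enol ether, and an arm epimer at C16 left by imperfect face selection in step 19 cannot cyclise. Fallback (radical instead of organopalladium bond formation): set out from enol ether 33. N-Iodosuccinimide gives the C13 α-iodo ketone F1; iodine-atom-transfer radical cyclisation (Et3B, air, benzene, 23 °C) gives the iodomethyl tricycle F2; elimination of HI with DBU rejoins the route at 34.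

2. Step 10. The enamine carbon is fully substituted and the nitroalkene carries a bulky cis-substituted cyclopropane at its β-carbon, so the addition may be slow or reversible, or face selection may be poor if the amine auxiliary and the chiral nitroalkene are mismatched. Fallback (conjugate addition with enolate alkylation in place of the imine Michael addition): set out from ketone 14 and aldehyde 9. Aldol condensation gives the enone F3; lithium divinylcuprate adds at C7 and the enolate is trapped with MeI (HMPA) to give the 2-methyl-2-(1-cyclopropylallyl) ketone F4, in which C11 rests on substrate control. Ozonolysis of the vinyl group then delivers 21, and C11 diastereomers would be separated at 22.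

3. Step 22. The double-bond migration may stop short if the exocyclic and ring isomers lie close in energy, and hydrogen-atom transfer to C7=C8 would open the neighbouring cyclopropane through a cyclopropylcarbinyl radical. Fallback (exchange of C27 instead of migration): set out from 34. Osmium tetroxide (cat.) with N-methylmorpholine N-oxide dihydroxylates the unhindered exocyclic methylene to diol F5, and NaIO4 cleaves it to triketone F6. F6 can enolise only toward C16 and is converted (KHMDS, PhNTf2) into enol triflate F7; palladium-catalysed coupling with Me2Zn (PdCl2(dppf), THF) rejoins the route at 35.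

Further compounds
F1 | step 21 | C13 α-iodo ketone derived from 33 | CC2(OCCO2)CC[C@H]1[C@@H](C3=C[C@@H]4C(=O)[C@@]3(C)C(I)C(=O)[C@@H]4[C@@H](C=C)[C@@H]5[C@H](CCC6(C)OCCO6)C5(C)C)C1(C)C
F2 | step 21 | syn-tricyclic 10,14-dione with iodomethyl group on C26 | CC7(OCCO7)CC[C@H]1[C@@H](C2=C[C@@H]3C(=O)[C@@]2(C)[C@H]2C(=O)[C@@H]3[C@H]([C@@H]4[C@H](CCC5(C)OCCO5)C4(C)C)C2CI)C1(C)C
F3 | step 10 | (E)-2-[(Kcp)methylidene]-4,4-dimethoxycyclohexan-1-one | CC2(OCCO2)CC[C@H]1[C@@H](/C=C3\CC(OC)(OC)CCC3=O)C1(C)C
F4 | step 10 | (2S)-4,4-dimethoxy-2-methyl-2-[1-(Kcp)prop-2-enyl]cyclohexan-1-one | CC2(OCCO2)CC[C@H]1[C@@H](C(C=C)[C@@]3(C)C(=O)CCC(OC)(OC)C3)C1(C)C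
F5 | step 22 | C26,C27-diol derived from 34 | CC7(OCCO7)CC[C@H]1[C@@H](C2=C[C@@H]3C(=O)[C@@]2(C)[C@H]2C(=O)[C@@H]3[C@H]([C@@H]4[C@H](CCC5(C)OCCO5)C4(C)C)C2(O)CO)C1(C)C
F6 | step 22 | syn-tricyclic 10,14,26-trione | CC7(OCCO7)CC[C@H]1[C@@H](C2=C[C@@H]3C(=O)[C@@]2(C)[C@H]2C(=O)[C@@H]3[C@H]([C@@H]4[C@H](CCC5(C)OCCO5)C4(C)C)C2=O)C1(C)C
F7 | step 22 | C16=C26 enol triflate of F6 | CC7(OCCO7)CC[C@H]1[C@@H](C2=C[C@@H]3C(=O)[C@@]2(C)[C@H]2C(=O)[C@@H]3C([C@@H]4[C@H](CCC5(C)OCCO5)C4(C)C)=C2OS(=O)(=O)C(F)(F)F)C1(C)C
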